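The chromene is cut at the two bonds that tie its pyran ring to the benzene ring, C4–C4a and O1–C8a, which end on the adjacent aromatic carbons C4a and C8a. This leaves the four-atom unit O1–C2(CH3)–C3=C4 intact; it is taken from C1–C3 of solanesol as an (R,Z)-1-iodoalk-1-en-3-ol whose tertiary carbinol carbon (future C2) is set by Sharpless epoxidation. The arene partner is an ortho-bromo arylboronate with the C6 oxygen silylated. One palladium catalyst joins both bonds in a single flask, Suzuki coupling first and C–O coupling second, so the pyran ring closes while the C2–O bond stays untouched. Fluoride then frees the phenol.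

Key step: step 8

Remark 1: R below is the (3E,7E,11E,15E,19E,23E,27E)-4,8,12,16,20,24,28,32-octamethyltritriaconta-3,7,11,15,19,23,27,31-octaen-1-yl chain (C4–C36 of solanesol with eight of its methyl groups). Solanesol is numbered from the carbinol carbon C1; the chromene is numbered O1, C2, C3, C4, C4a, C5–C8, C8a.

Remark 2: the C6 phenol is carried as its triisopropylsilyl ether and not as an acetal, so that the last step needs buffered fluoride instead of acid, which the 2H-chromene and the eight trisubstituted alkenes tolerate better; the bulky group also shields its ortho position in steps 6 and 7.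

Remark 3: compounds 14 and 15 are handled under argon in amber glassware, because 2H-chromenes can ring-open under UV light and thereby racemise at C2.

Step 1
Reactants: 1 solanesol
Product: 2 (2R,3R)-2,3-epoxysolanesol
Conditions: Ti(OiPr)4 (10 mol %), D-(−)-diisopropyl tartrate (12 mol %), TBHP (2 equiv, in decane), 4 Å MS, CH2Cl2, −20 °C
Reagents that add atoms: tert-butyl hydroperoxide, CC(C)(C)OO
Why: Katsuki–Sharpless asymmetric epoxidation, in which only the allylic alcohol binds titanium so that the 2,3-alkene alone is oxidised, and the D-(−)-tartrate ligand directs oxygen to the face that gives the (2R,3R)-epoxide (E-3-methylalk-2-en-1-ols of the geraniol type give the 2S,3S series with L-(+)-tartrate), which fixes the future C2 of the chromene.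

Step 2
Reactants: 2 (2R,3R)-2,3-epoxysolanesol
Product: 3 (2S,3R)-2,3-epoxysolanesyl chloride
Conditions: PPh3 (1.5 equiv), CCl4, NaHCO3, reflux
Reagents that add atoms: tetrachloromethane, ClC(Cl)(Cl)Cl
Why: Appel chlorination replaces the primary hydroxyl by chloride at C1 under buffered, non-acidic conditions that should leave the oxirane, both stereocentres and the eight alkenes alone (the C2 descriptor becomes S only because chlorine changes the CIP ranking).

Step 3
Reactants: 3 (2S,3R)-2,3-epoxysolanesyl chloride
Product: 5 (3R)-3-methyl-3-hydroxy-alk-1-yne R–C(CH3)(OH)–C≡CH, via chloroalkenol lithium alkoxide 4 (not isolated)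
Conditions: n-BuLi (3.5 equiv), THF, −40 → −20 °C; aq NH4Cl
Reagents that add atoms: none
Why: Base-induced double elimination of a 2,3-epoxy chloride to a propargylic alcohol, in which lithiation at C1 opens the oxirane to the chloroalkene alkoxide 4, loss of HCl then gives the acetylide, and C3 keeps its C–O bond and therefore its R configuration.

Step 4
Reactants: 5 (3R)-alkynol R–C(CH3)(OH)–C≡CH
Product: 7 (1Z,3R)-1-iodoalk-1-en-3-ol R–C(CH3)(OH)–CH=CH–I, via cyclic alkenylaluminate 6 (not isolated)
Conditions: Red-Al (2.5 equiv), THF, 0 °C → rt; EtOAc, then I2 (1.2 equiv), −78 → −20 °C; aq Na2S2O3, Rochelle salt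
Reagents that add atoms: iodine, II
Why: Hydroxyl-directed trans-hydroalumination of the propargylic alkoxide places aluminium on C1 cis to the carbinol carbon in the five-membered aluminate 6, and iodinolysis with retention should give the Z-iodoalkene, while isolated alkenes are inert to the hydride.

Step 5
Reactants: 8 2,3-dimethylphenol
Product: 9 (2,3-dimethylphenoxy)triisopropylsilane
Conditions: TIPSCl (1.2 equiv), imidazole (2.5 equiv), DMF, rt → 40 °C
Reagents that add atoms: triisopropylsilyl chloride, CC(C)[Si](Cl)(C(C)C)C(C)C
Why: Imidazole-mediated O-silylation of a phenol gives a bulky aryl silyl ether that should withstand borylation, bromination and the phosphate base of step 8 and later leaves with fluoride.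

Step 6
Reactants: 9 (2,3-dimethylphenoxy)triisopropylsilane; 10 bis(pinacolato)diboron
Product: 11 [2,3-dimethyl-5-(4,4,5,5-tetramethyl-1,3,2-dioxaborolan-2-yl)phenoxy]triisopropylsilane
Conditions: [Ir(OMe)(cod)]2 (1.5 mol %), dtbpy (3 mol %), 10 (1.0 equiv), THF, 80 °C
Reagents that add atoms: none
Why: Iridium-catalysed C–H borylation (Ishiyama–Miyaura–Hartwig borylation) is governed by sterics, and C5 is the only ring C–H without an ortho substituent.

Step 7
Reactants: 11 [2,3-dimethyl-5-(pinacolboryl)phenoxy]triisopropylsilane
Product: 12 2-bromo-3,4-dimethyl-5-(triisopropylsilyloxy)phenylboronic acid pinacol ester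
Conditions: NBS (1.05 equiv), MeCN, 0 °C → rt, dark
Reagents that add atoms: N-bromosuccinimide, O=C1CCC(=O)N1Br
Why: Electrophilic aromatic bromination should go para to the silyloxy group (also ortho to a methyl), because the alternative ortho position is shielded by the triisopropylsilyl group, and polar conditions in the dark avoid benzylic bromination and leave the C–B bond in place.

Step 8
Reactants: 7 (1Z,3R)-1-iodoalk-1-en-3-ol (1.0 equiv); 12 2-bromo-3,4-dimethyl-5-(triisopropylsilyloxy)phenylboronic acid pinacol ester (1.15 equiv)
Product: 14 plastochromenol-8 triisopropylsilyl ether, via bromostyrenyl carbinol 13 (not isolated)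
Conditions: tBuXPhos Pd G3 (5 mol %), K3PO4 (4 equiv), H2O (3 equiv), toluene, 40 °C; then powdered 4 Å MS, 80 °C; Ar, dark
Reagents that add atoms: none
Why: Proposed new method: Pd(0) should add to the alkenyl C–I bond of 7 well before it touches the electron-rich, doubly ortho-flanked C–Br bond of 12; phosphate-assisted transmetalation from boron and reductive elimination with retention of the cis geometry give bromostyrene 13 (C4–C4a), and on warming the same catalyst inserts into C8a–Br, the tertiary hydroxyl is deprotonated on palladium, and C–O reductive elimination joins O1 to C8a. The nearest known reactions are the stereoretentive Suzuki–Miyaura coupling of Z-alkenyl iodides and the Buchwald–Hartwig-type intramolecular etherification of tertiary alcohols with aryl bromides, which have not been run as one annulation. The pyran ring closes by intramolecular O-arylation through a seven-membered oxapalladacycle that contracts to the six-membered ring on reductive elimination. No stereocentre is formed: C2 keeps its R configuration because none of its bonds is broken (no ionisation, no o-quinone methide), and as it bears no hydrogen the alkoxide cannot undergo β-hydride elimination. The step needs iodide-before-bromide chemoselectivity and retention of the Z alkene, which holds the alkoxide next to C8a; the reactivity gap between the two halides at 40 °C provides the first. Phosphate is used instead of an alkoxide base, which would turn the Z-iodoalkene into the alkyne by anti elimination and attack the silyl ether, and light is excluded.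

Step 9
Reactants: 14 plastochromenol-8 triisopropylsilyl ether
Product: 15 plastochromenol-8
Conditions: TBAF (1.2 equiv), AcOH (1.2 equiv), THF, 0 °C, Ar, dark
Reagents that add atoms: none
Why: Fluoride-mediated desilylation cleaves the aryl silyl ether at silicon under buffered, near-neutral conditions, so the 2H-chromene, the trisubstituted alkenes and C2 should not be touched.

Compound list
1 | solanesol, (2E,6E,10E,14E,18E,22E,26E,30E)-3,7,11,15,19,23,27,31,35-nonamethylhexatriaconta-2,6,10,14,18,22,26,30,34-nonaen-1-ol | CC(C)=CCC/C(C)=C/CC/C(C)=C/CC/C(C)=C/CC/C(C)=C/CC/C(C)=C/CC/C(C)=C/CC/C(C)=C/CC/C(C)=C/CO | starting material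
2 | (2R,3R)-2,3-epoxysolanesol, [(2R,3R)-3-methyl-3-R-oxiran-2-yl]methanol | CC(C)=CCC/C(C)=C/CC/C(C)=C/CC/C(C)=C/CC/C(C)=C/CC/C(C)=C/CC/C(C)=C/CC/C(C)=C/CC[C@@]1(C)O[C@@H]1CO | intermediate
3 | (2S,3R)-2,3-epoxysolanesyl chloride, (2S,3R)-2-(chloromethyl)-3-methyl-3-R-oxirane (same spatial arrangement as 2) | CC(C)=CCC/C(C)=C/CC/C(C)=C/CC/C(C)=C/CC/C(C)=C/CC/C(C)=C/CC/C(C)=C/CC/C(C)=C/CC[C@@]1(C)O[C@@H]1CCl | intermediate
4 | (1E,3R)-1-chloro-3,7,11,15,19,23,27,31,35-nonamethylhexatriaconta-1,6,10,14,18,22,26,30,34-nonaen-3-ol, present as its lithium alkoxide (drawn E; either geometry converges on 5) | CC(C)=CCC/C(C)=C/CC/C(C)=C/CC/C(C)=C/CC/C(C)=C/CC/C(C)=C/CC/C(C)=C/CC/C(C)=C/CC[C@@](C)(O)/C=C/Cl | intermediate (not isolated)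
5 | (3R,6E,10E,14E,18E,22E,26E,30E)-3,7,11,15,19,23,27,31,35-nonamethylhexatriaconta-6,10,14,18,22,26,30,34-octaen-1-yn-3-ol | CC(C)=CCC/C(C)=C/CC/C(C)=C/CC/C(C)=C/CC/C(C)=C/CC/C(C)=C/CC/C(C)=C/CC/C(C)=C/CC[C@@](C)(O)C#C | intermediate
6 | sodium (5R)-2,2-bis(2-methoxyethoxy)-5-methyl-5-R-1-oxa-2-aluminatacyclopent-3-ene (cyclic alkenylaluminate) | CC(C)=CCC/C(C)=C/CC/C(C)=C/CC/C(C)=C/CC/C(C)=C/CC/C(C)=C/CC/C(C)=C/CC/C(C)=C/CC[C@@]1(C)O[Al-](OCCOC)(OCCOC)C=C1.[Na+] | intermediate (not isolated)
7 | (1Z,3R,6E,10E,14E,18E,22E,26E,30E)-1-iodo-3,7,11,15,19,23,27,31,35-nonamethylhexatriaconta-1,6,10,14,18,22,26,30,34-nonaen-3-ol | CC(C)=CCC/C(C)=C/CC/C(C)=C/CC/C(C)=C/CC/C(C)=C/CC/C(C)=C/CC/C(C)=C/CC/C(C)=C/CC[C@@](C)(O)/C=C\I | intermediate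
8 | 2,3-dimethylphenol | Cc1cccc(O)c1C | starting material
9 | (2,3-dimethylphenoxy)triisopropylsilane | Cc1cccc(O[Si](C(C)C)(C(C)C)C(C)C)c1C | intermediate
10 | bis(pinacolato)diboron | CC1(C)OB(OC1(C)C)B1OC(C)(C)C(C)(C)O1 | starting material
11 | [2,3-dimethyl-5-(4,4,5,5-tetramethyl-1,3,2-dioxaborolan-2-yl)phenoxy]triisopropylsilane | Cc1cc(B2OC(C)(C)C(C)(C)O2)cc(O[Si](C(C)C)(C(C)C)C(C)C)c1C | intermediate
12 | 2-bromo-3,4-dimethyl-5-(triisopropylsilyloxy)phenylboronic acid pinacol ester | CC1(C)OB(OC1(C)C)c1cc(O[Si](C(C)C)(C(C)C)C(C)C)c(C)c(C)c1Br | intermediate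
13 | (1Z,3R,6E,10E,14E,18E,22E,26E,30E)-1-[2-bromo-3,4-dimethyl-5-(triisopropylsilyloxy)phenyl]-3,7,11,15,19,23,27,31,35-nonamethylhexatriaconta-1,6,10,14,18,22,26,30,34-nonaen-3-ol | CC(C)=CCC/C(C)=C/CC/C(C)=C/CC/C(C)=C/CC/C(C)=C/CC/C(C)=C/CC/C(C)=C/CC/C(C)=C/CC[C@@](C)(O)/C=C\c1cc(O[Si](C(C)C)(C(C)C)C(C)C)c(C)c(C)c1Br | intermediate (not isolated)
14 | plastochromenol-8 triisopropylsilyl ether, triisopropyl{[(2R)-2,7,8-trimethyl-2-R-2H-chromen-6-yl]oxy}silane | CC(C)=CCC/C(C)=C/CC/C(C)=C/CC/C(C)=C/CC/C(C)=C/CC/C(C)=C/CC/C(C)=C/CC/C(C)=C/CC[C@]1(C)C=Cc2cc(O[Si](C(C)C)(C(C)C)C(C)C)c(C)c(C)c2O1 | intermediate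
15 | plastochromenol-8, (2R)-2,7,8-trimethyl-2-R-2H-chromen-6-ol | CC(C)=CCC/C(C)=C/CC/C(C)=C/CC/C(C)=C/CC/C(C)=C/CC/C(C)=C/CC/C(C)=C/CC/C(C)=C/CC[C@]1(C)C=Cc2cc(O)c(C)c(C)c2O1 | target

Total step count: 9 (four to the iodoalkene, three to the arylboronate, the annulation, the desilylation).
Longest linear sequence: 6 steps (steps 1, 2, 3, 4, 8, 9).

Steps most likely to fail

Step 8 (Proposed new method). The aryl C–Br bond may enter the catalytic cycle too early, so that 12 couples with itself. The cis geometry may be lost at the alkenylpalladium stage, after which the alkoxide can no longer reach C8a. C–O reductive elimination from the electron-rich arylpalladium alkoxide may be slow, so that hydrodebromination or attack by residual water takes over. The silyl ether may be slowly lost. The fallback uses known chemistry and makes the two bonds in two separate, individually established operations. It sets out from 7 and 12: a conventional Suzuki–Miyaura coupling with Pd(PPh3)4 and aqueous K3PO4 in THF at 40 °C, a catalyst that leaves the hindered aryl bromide alone, should give bromostyrenyl carbinol 13, which is now isolated and freed from boron residues. In a dry flask 13 is then cyclised by the palladium-catalysed intramolecular etherification of a tertiary alcohol with an aryl bromide (Pd(OAc)2, 2-(di-tert-butylphosphino)-1,1′-binaphthyl, Cs2CO3, toluene, 70 °C), which returns to the route at 14. This fallback makes no compound outside the list (F0).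

Step 4. The hydride may metalate the terminal alkyne C–H in competition with the directed hydroalumination, which would give alkene without iodine or over-iodinated material. Iodine may also attack the 6,7-alkene with help from the neighbouring alkoxide (iodoetherification). In the fallback, iodine is put on first and the cis pair of hydrogens is added afterwards. It sets out from 5: double deprotonation with n-BuLi (2.1 equiv, THF, −78 °C) and iodination of the acetylide with I2 (1.0 equiv) should give (3R)-1-iodo-3,7,11,15,19,23,27,31,35-nonamethylhexatriaconta-6,10,14,18,22,26,30,34-octaen-1-yn-3-ol F1. Syn reduction of the iodoalkyne with diimide, generated from 2-nitrobenzenesulfonylhydrazide and Et3N in THF/i-PrOH at rt and much slower on trisubstituted alkenes, should then give the Z-iodoalkene and return to the route at 7.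

Step 7. Bromination may occur ortho instead of para to the silyloxy group, ipso at the carbon–boron bond, or by a radical path at a benzylic methyl. The fallback reverses the order of halogenation and borylation. It sets out from 9: NBS in MeCN should brominate para to the silyloxy group while no boron is present, giving (4-bromo-2,3-dimethylphenoxy)triisopropylsilane F2. Iridium-catalysed borylation of F2 with 10 ([Ir(OMe)(cod)]2, dtbpy, THF, 80 °C) then has only two C–H bonds to choose from; the one next to the bulky silyloxy group is shielded, so boron should enter next to bromine, and the sequence returns to the route at 12.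

Further compounds
F0 | step 8 | none | none
F1 | step 4 | (3R,6E,10E,14E,18E,22E,26E,30E)-1-iodo-3,7,11,15,19,23,27,31,35-nonamethylhexatriaconta-6,10,14,18,22,26,30,34-octaen-1-yn-3-ol | CC(C)=CCC/C(C)=C/CC/C(C)=C/CC/C(C)=C/CC/C(C)=C/CC/C(C)=C/CC/C(C)=C/CC/C(C)=C/CC[C@@](C)(O)C#CI
F2 | step 7 | (4-bromo-2,3-dimethylphenoxy)triisopropylsilane | CC(C)[Si](Oc1ccc(Br)c(C)c1C)(C(C)C)C(C)C
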